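**Retrosynthetic overview**

1. Ring labels: A is the terminal 2,4,6-trihydroxyphenoxy ring, B the central 1,3,5-trioxygenated ring, C the ring that carries the biaryl bond, D the trihydroxyphenyl ring. Ring C is numbered C1 (oxygen to ring B), C2 (OH), C3 (the only CH), C4 (OH), C5 (bond to ring D), C6 (OH).
2. Last step: cleavage of all ten alkyl ethers (nine methyl, one ethyl) of 19. Before it, the C1–O–ring B diaryl ether is made by copper-catalysed O-arylation of ring-C phenol 14 with the A–B bromide 18.
3. Ring C is the only ring that is built. In a Dötz benzannulation the alkenyl(methoxy)carbene complex 9 supplies C4, C5 (already bearing ring D) and C6, ethoxyacetylene supplies C2 and C3, and a CO ligand supplies C1 (new bonds C3–C4, C1–C2, C1–C6).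
4. Feature on which this rests: ring C has para oxygens at C1 and C4, ring D on C5 and a single hydrogen at C3, which is the 4-alkoxyphenol pattern this benzannulation produces. The tetra-ortho-substituted C5–ring D bond is carried in as an unhindered aryl–alkenyl bond.
5. Complex 9 comes from 2,4,6-trimethoxybenzaldehyde (methoxymethylenation, bromination–dehydrobromination, Br–Li exchange/Cr(CO)6/Me3OBF4). The same aldehyde gives ring A by Dakin oxidation. Rings A, B and D are bought as benzene rings.

Key step: step 4

Remark: the target has no stereocentre and the C5–ring D axis is not stereogenic (ring D is symmetrically substituted), so only the alkene geometry of the carbene precursor needs attention; ethoxyacetylene is taken as its commercial solution in hexanes.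

**Route**

Step 1
Reactants: 1 2,4,6-trimethoxybenzaldehyde; 2 (methoxymethyl)triphenylphosphonium chloride
Product: 3 1,3,5-trimethoxy-2-(2-methoxyethenyl)benzene (E/Z mixture)
Conditions: KOtBu, THF, 0 °C → rt
Reagents that add atoms: none
Why: Wittig methoxymethylenation with an unstabilised ylide should proceed even on this hindered, electron-rich aldehyde, and the E/Z mixture is of no consequence because both isomers converge in step 2.

Step 2
Reactants: 3 1,3,5-trimethoxy-2-(2-methoxyethenyl)benzene
Product: 5 2-[(Z)-1-bromo-2-methoxyethenyl]-1,3,5-trimethoxybenzene, via dibromide 4 (not isolated)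
Conditions: Br2 (1.0 equiv), CH2Cl2, −78 °C; then DBU, −78 °C → rt
Reagents that add atoms: bromine, BrBr
Why: Bromination–dehydrobromination of an enol ether: the α-bromo ether of 4 should ionise to an oxocarbenium ion and lose the acidified benzylic proton, which leaves bromine on the aryl-bearing carbon and favours the Z isomer (Br cis to OMe, bulky aryl cis to H).

Step 3
Reactants: 5 2-[(Z)-1-bromo-2-methoxyethenyl]-1,3,5-trimethoxybenzene; 6 chromium hexacarbonyl, Cr(CO)6
Product: 9 pentacarbonyl[(2Z)-1,3-dimethoxy-2-(2,4,6-trimethoxyphenyl)prop-2-en-1-ylidene]chromium, via alkenyllithium 7 (not isolated), via lithium acylchromate 8 (not isolated)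
Conditions: t-BuLi (2.0 equiv), THF, −78 °C; Cr(CO)6, −78 → 0 °C; solvent swap; Me3OBF4, CH2Cl2, 0 °C
Reagents that add atoms: trimethyloxonium tetrafluoroborate, C[O+](C)C.F[B-](F)(F)F
Why: Fischer carbene synthesis: bromine–lithium exchange with retention gives the alkenyllithium with Li cis to OMe (the geometry that resists β-elimination of LiOMe), which should add to a CO ligand of Cr(CO)6 to give the acylchromate that the hard oxonium salt methylates on oxygen.

Step 4
Reactants: 9 pentacarbonyl[(2Z)-1,3-dimethoxy-2-(2,4,6-trimethoxyphenyl)prop-2-en-1-ylidene]chromium; 10 ethoxyacetylene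
Product: 14 6-ethoxy-2,4-dimethoxy-3-(2,4,6-trimethoxyphenyl)phenol (4-ethoxy-2,2',4',6,6'-pentamethoxybiphenyl-3-ol), via dienylcarbene complex 11 (not isolated), via dienylketene complex 12 (not isolated), via Cr(CO)3-bound phenol 13 (not isolated)
Conditions: 10 (3 equiv), THF (0.05 M), 50 °C, Ar; then air, MeCN, rt
Reagents that add atoms: none
Why: Dötz benzannulation: thermal loss of one CO ligand from 9 lets ethoxyacetylene coordinate and insert into the Cr=C bond, so that its unsubstituted carbon (C3) bonds to the electrophilic carbene carbon (C4) and the ethoxy-bearing carbon (C2) becomes the new, alkoxy-stabilised carbene carbon of dienylcarbene complex 11. Migration of a CO ligand onto that carbon forms the C1–C2 bond and gives the chromium-bound dienylketene 12. Ring C then closes by a thermal 6π electrocyclisation in which the ketene carbon C1 bonds to the methoxy-bearing alkene terminus C6, and enolisation of the resulting cyclohexadienone gives the phenol as its Cr(CO)3 complex 13, from which air removes the metal. The closest known reactions are the benzannulation of alkenyl(alkoxy)carbene chromium complexes with terminal alkynes and the CO insertion–electrocyclisation of dienyl(alkoxy)carbene chromium complexes to ortho-alkoxyphenols. No stereocentre is formed, and the geometry of the C5=C6 bond is immaterial because C6 ends as an aromatic carbon. The one selectivity needed, the regiochemistry of alkyne insertion, is secured in two ways: the terminal CH is the smaller alkyne end and so is the one taken up by the carbene carbon, and the polarisation of the ynol ether places its electron-rich CH carbon on that same carbon.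

Step 5
Reactants: 1 2,4,6-trimethoxybenzaldehyde
Product: 16 2,4,6-trimethoxyphenol, via aryl formate 15 (not isolated)
Conditions: mCPBA (1.1 equiv), CH2Cl2, 0 °C → rt; then K2CO3 (cat.), MeOH, rt
Reagents that add atoms: 3-chloroperbenzoic acid (mCPBA), OOC(=O)c1cccc(Cl)c1
Why: Dakin-type Baeyer–Villiger oxidation: the very electron-rich aryl group should migrate to oxygen in preference to hydride, giving the aryl formate, which mild methanolysis cleaves to the phenol.

Step 6
Reactants: 16 2,4,6-trimethoxyphenol; 17 1,3-dibromo-5-methoxybenzene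
Product: 18 1-bromo-3-methoxy-5-(2,4,6-trimethoxyphenoxy)benzene
Conditions: 17 (3 equiv), CuI (10 mol %), picolinic acid (20 mol %), K3PO4, DMSO, 90 °C, Ar
Reagents that add atoms: none
Why: Ullmann-type copper-catalysed O-arylation with a ligand system suited to ortho-disubstituted phenols, in which the threefold excess of the symmetrical dibromide should hold the reaction at monosubstitution.

Step 7
Reactants: 14 6-ethoxy-2,4-dimethoxy-3-(2,4,6-trimethoxyphenyl)phenol; 18 1-bromo-3-methoxy-5-(2,4,6-trimethoxyphenoxy)benzene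
Product: 19 1-ethoxy-3,5-dimethoxy-2-[3-methoxy-5-(2,4,6-trimethoxyphenoxy)phenoxy]-4-(2,4,6-trimethoxyphenyl)benzene
Conditions: CuI (20 mol %), picolinic acid (40 mol %), K3PO4, DMSO, 100 °C, Ar
Reagents that add atoms: none
Why: Ullmann-type O-arylation of the single free phenol (the CO-derived oxygen at C1) with the single aryl bromide, under a catalyst system that tolerates phenols flanked by two ortho alkoxy groups; all other oxygens are blocked as ethers.

Step 8
Reactants: 19 1-ethoxy-3,5-dimethoxy-2-[3-methoxy-5-(2,4,6-trimethoxyphenoxy)phenoxy]-4-(2,4,6-trimethoxyphenyl)benzene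
Product: 20 3-[3-hydroxy-5-(2,4,6-trihydroxyphenoxy)phenoxy]biphenyl-2,2',4,4',6,6'-hexol (CNP0260439.0)
Conditions: BBr3 (30 equiv), CH2Cl2, −78 °C → rt; then H2O, 0 °C (degassed, Ar)
Reagents that add atoms: none
Why: Lewis-acid ether cleavage: bromide attacks the methyl or ethyl carbon of each boron-complexed aryl alkyl ether, whereas the diaryl ether and biaryl bonds offer no sp3 carbon for substitution and should survive.

**Compound list**

1 | 2,4,6-trimethoxybenzaldehyde | COc1cc(OC)c(C=O)c(OC)c1 | starting material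
2 | (methoxymethyl)triphenylphosphonium chloride | COC[P+](c1ccccc1)(c1ccccc1)c1ccccc1.[Cl-] | starting material
3 | 1,3,5-trimethoxy-2-(2-methoxyethenyl)benzene (E/Z mixture) | COC=Cc1c(OC)cc(OC)cc1OC | intermediate
4 | 2-(1,2-dibromo-2-methoxyethyl)-1,3,5-trimethoxybenzene (diastereomer mixture) | COC(Br)C(Br)c1c(OC)cc(OC)cc1OC | intermediate
5 | 2-[(Z)-1-bromo-2-methoxyethenyl]-1,3,5-trimethoxybenzene | CO/C=C(\Br)c1c(OC)cc(OC)cc1OC | intermediate
6 | chromium hexacarbonyl, Cr(CO)6 | O=C=[Cr](=C=O)(=C=O)(=C=O)(=C=O)=C=O | starting material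
7 | [(E)-2-methoxy-1-(2,4,6-trimethoxyphenyl)ethenyl]lithium (Li cis to OMe) | CO/C=C(\[Li])c1c(OC)cc(OC)cc1OC | intermediate
8 | lithium pentacarbonyl[(Z)-3-methoxy-2-(2,4,6-trimethoxyphenyl)prop-2-enoyl]chromate | CO/C=C(\C([O-])=[Cr](=C=O)(=C=O)(=C=O)(=C=O)=C=O)c1c(OC)cc(OC)cc1OC.[Li+] | intermediate
9 | pentacarbonyl[(2Z)-1,3-dimethoxy-2-(2,4,6-trimethoxyphenyl)prop-2-en-1-ylidene]chromium | COC(=[Cr](=C=O)(=C=O)(=C=O)(=C=O)=C=O)/C(=C\OC)c1c(OC)cc(OC)cc1OC | intermediate
10 | ethoxyacetylene | C#COCC | starting material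
11 | tetracarbonyl[(2E,4Z)-1-ethoxy-3,5-dimethoxy-4-(2,4,6-trimethoxyphenyl)penta-2,4-dien-1-ylidene]chromium | CCOC(=[Cr](=C=O)(=C=O)(=C=O)=C=O)/C=C(/OC)\C(=C/OC)c1c(OC)cc(OC)cc1OC | intermediate
12 | tricarbonylchromium complex of (3E,5Z)-2-ethoxy-4,6-dimethoxy-5-(2,4,6-trimethoxyphenyl)hexa-1,3,5-trien-1-one | CCOC(=C=O)/C=C(/OC)\C(=C/OC)c1c(OC)cc(OC)cc1OC.[Cr](=C=O)(=C=O)=C=O | intermediate
13 | tricarbonyl[η6-6-ethoxy-2,4-dimethoxy-3-(2,4,6-trimethoxyphenyl)phenol]chromium (metal on ring C) | CCOc1cc(OC)c(-c2c(OC)cc(OC)cc2OC)c(OC)c1O.[Cr](=C=O)(=C=O)=C=O | intermediate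
14 | 6-ethoxy-2,4-dimethoxy-3-(2,4,6-trimethoxyphenyl)phenol | CCOc1cc(OC)c(-c2c(OC)cc(OC)cc2OC)c(OC)c1O | intermediate
15 | 2,4,6-trimethoxyphenyl formate | COc1cc(OC)c(OC=O)c(OC)c1 | intermediate
16 | 2,4,6-trimethoxyphenol | COc1cc(OC)c(O)c(OC)c1 | intermediate
17 | 1,3-dibromo-5-methoxybenzene | COc1cc(Br)cc(Br)c1 | starting material
18 | 1-bromo-3-methoxy-5-(2,4,6-trimethoxyphenoxy)benzene | COc1cc(Br)cc(Oc2c(OC)cc(OC)cc2OC)c1 | intermediate
19 | 1-ethoxy-3,5-dimethoxy-2-[3-methoxy-5-(2,4,6-trimethoxyphenoxy)phenoxy]-4-(2,4,6-trimethoxyphenyl)benzene | CCOc1cc(OC)c(-c2c(OC)cc(OC)cc2OC)c(OC)c1Oc1cc(OC)cc(Oc2c(OC)cc(OC)cc2OC)c1 | intermediate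
20 | 3-[3-hydroxy-5-(2,4,6-trihydroxyphenoxy)phenoxy]biphenyl-2,2',4,4',6,6'-hexol | Oc1cc(Oc2c(O)cc(O)cc2O)cc(Oc2c(O)cc(O)c(-c3c(O)cc(O)cc3O)c2O)c1 | target

Total step count: 8. Longest linear sequence: 6 steps (steps 1, 2, 3, 4, 7 and 8, from aldehyde 1).

**Steps most likely to fail**

Step 4. The sequence may stall after alkyne insertion, because a CO ligand migrates only slowly onto an alkoxy-stabilised carbene carbon. It may also divert to five-membered-ring closure without CO uptake, or the ynol ether may oligomerise on the metal. The fallback gives up the benzannulation and makes the C–D biaryl by cross-coupling, setting out from phenol 16 and coming back to the route at target 20. Phenol 16 would be benzylated (benzyl bromide, K2CO3, DMF) to 2-(benzyloxy)-1,3,5-trimethoxybenzene F1. NBS in MeCN at 0 °C would brominate one of the two equivalent free positions to give 3-(benzyloxy)-1-bromo-2,4,6-trimethoxybenzene F2. Suzuki–Miyaura coupling of F2 with commercial (2,4,6-trimethoxyphenyl)boronic acid (Pd(OAc)2, SPhos, K3PO4, toluene/water, 100 °C) would give 3-(benzyloxy)-2,2',4,4',6,6'-hexamethoxybiphenyl F3. Hydrogenolysis (H2, Pd on carbon, EtOAc) would free 2,4,6-trimethoxy-3-(2,4,6-trimethoxyphenyl)phenol F4, the all-methyl analogue of 14. O-arylation of F4 with bromide 18 under the conditions of step 7 would give 1,3,5-trimethoxy-2-[3-methoxy-5-(2,4,6-trimethoxyphenoxy)phenoxy]-4-(2,4,6-trimethoxyphenyl)benzene F5, and BBr3 as in step 8 would convert F5 into 20.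

Step 7. Carbon–oxygen bond formation at a phenoxide flanked by two alkoxy groups with an electron-rich bromide may be slow, allowing reductive loss of bromine from 18 or oxidative degradation of the electron-rich phenol. The fallback turns the electrophile into a boron nucleophile and forms the ether oxidatively, setting out from bromide 18 and coming back at 19. Bromine–lithium exchange with in-situ borate trapping (B(OiPr)3, n-BuLi, THF, −78 °C, then aqueous acid) would give [3-methoxy-5-(2,4,6-trimethoxyphenoxy)phenyl]boronic acid F10. Chan–Lam coupling of F10 with phenol 14 (stoichiometric Cu(OAc)2, pyridine, 4 Å molecular sieves, CH2Cl2, air, rt) would give 19.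

Step 2. Electrophilic bromine may attack the trimethoxyphenyl ring in competition with the enol ether. Elimination may also run in the other sense (loss of the benzylic bromide), or give the E bromide, whose lithio derivative would eliminate LiOMe in step 3. The fallback avoids electrophilic bromine and sets the alkene geometry through a chelated enolate, setting out from aldehyde 1 and coming back at alkenyllithium 7 in step 3. Addition of methoxymethyllithium (from Bu3SnCH2OMe and n-BuLi, THF, −78 °C) to 1 would give 2-methoxy-1-(2,4,6-trimethoxyphenyl)ethanol F6. Dess–Martin periodinane would oxidise it to 2-methoxy-1-(2,4,6-trimethoxyphenyl)ethanone F7. Enolisation with KN(SiMe3)2 and trapping with PhNTf2 (THF, −78 °C) would give (Z)-2-methoxy-1-(2,4,6-trimethoxyphenyl)ethenyl trifluoromethanesulfonate F8, with OTf cis to OMe. Stannylation (Pd(PPh3)4, Me3SnSnMe3, LiCl, THF, 60 °C) would give trimethyl[(Z)-2-methoxy-1-(2,4,6-trimethoxyphenyl)ethenyl]stannane F9, and tin–lithium exchange of F9 with MeLi (THF, −78 °C) would deliver 7 for addition to Cr(CO)6 and methylation as in step 3.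

**Further compounds**

F1 | step 4 | 2-(benzyloxy)-1,3,5-trimethoxybenzene | COc1cc(OC)c(OCc2ccccc2)c(OC)c1
F2 | step 4 | 3-(benzyloxy)-1-bromo-2,4,6-trimethoxybenzene | COc1cc(OC)c(OCc2ccccc2)c(OC)c1Br
F3 | step 4 | 3-(benzyloxy)-2,2',4,4',6,6'-hexamethoxybiphenyl | COc1cc(OC)c(OCc2ccccc2)c(OC)c1-c1c(OC)cc(OC)cc1OC
F4 | step 4 | 2,4,6-trimethoxy-3-(2,4,6-trimethoxyphenyl)phenol | COc1cc(OC)c(O)c(OC)c1-c1c(OC)cc(OC)cc1OC
F5 | step 4 | 1,3,5-trimethoxy-2-[3-methoxy-5-(2,4,6-trimethoxyphenoxy)phenoxy]-4-(2,4,6-trimethoxyphenyl)benzene | COc1cc(Oc2c(OC)cc(OC)cc2OC)cc(Oc2c(OC)cc(OC)c(-c3c(OC)cc(OC)cc3OC)c2OC)c1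
F6 | step 2 | 2-methoxy-1-(2,4,6-trimethoxyphenyl)ethanol | COCC(O)c1c(OC)cc(OC)cc1OC
F7 | step 2 | 2-methoxy-1-(2,4,6-trimethoxyphenyl)ethanone | COCC(=O)c1c(OC)cc(OC)cc1OC
F8 | step 2 | (Z)-2-methoxy-1-(2,4,6-trimethoxyphenyl)ethenyl trifluoromethanesulfonate | CO/C=C(\OS(=O)(=O)C(F)(F)F)c1c(OC)cc(OC)cc1OC
F9 | step 2 | trimethyl[(Z)-2-methoxy-1-(2,4,6-trimethoxyphenyl)ethenyl]stannane | CO/C=C(\[Sn](C)(C)C)c1c(OC)cc(OC)cc1OC
F10 | step 7 | [3-methoxy-5-(2,4,6-trimethoxyphenoxy)phenyl]boronic acid | COc1cc(B(O)O)cc(Oc2c(OC)cc(OC)cc2OC)c1
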